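The route rests on breaking the C2–C3 bond of the oxolane ring (O1, C2 carrying the arylmethyl carbon C1', C3, C4, C5). C3 sits at the ketone oxidation level and can therefore be an acyl radical, while C1', being benzylic, stabilises the radical generated when C2–C3 forms. In one operation a 5-exo acyl radical closure of a phenyl selenoester onto a styryl enol ether builds the ring, the C2–C3 bond and the 2,5-cis relationship. The precursor is an (S)-3-(styryloxy)glutarate with a selenoester on one arm and a methyl ester on the other; its stereocentre is bought. Hydride reduction, Weinreb ketone synthesis and hydrogenolysis then finish the target.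

Key step: step 8

Assumption: the enantiopure silyl-protected glutarate half-ester 1 (a statin side-chain building block) and the two benzyl-protected aromatic building blocks are taken as purchasable; the styryl ether is carried as an E/Z mixture (E drawn), since both geometries converge in the key step.

Design note: the stereocentre that becomes C5 is purchased with its two arms already differentiated, so no desymmetrisation of the acid-sensitive enol ether is needed. The acid arm of 1 becomes the selenoester, which leads to 5R in the ring.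

Step 1
Reactants: 1 (R)-3-[(tert-butyldimethylsilyl)oxy]-5-methoxy-5-oxopentanoic acid
Product: 2 1-allyl 5-methyl (S)-3-[(tert-butyldimethylsilyl)oxy]pentanedioate
Conditions: allyl bromide, KHCO3, DMF, rt
Reagents that add atoms: allyl bromide, C=CCBr
Why: Carboxylate O-alkylation (SN2 esterification) with a mild bicarbonate base should cap the free acid arm without touching the β-silyloxy ester or the stereocentre, whose descriptor becomes S only through the change in priorities.

Step 2
Reactants: 2 1-allyl 5-methyl (S)-3-[(tert-butyldimethylsilyl)oxy]pentanedioate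
Product: 3 1-allyl 5-methyl (S)-3-hydroxypentanedioate
Conditions: HF·pyridine, pyridine, THF, 0 °C to rt
Reagents that add atoms: none
Why: Fluoride-mediated silyl ether cleavage under buffered, weakly acidic conditions should free the alcohol without the β-elimination that a basic fluoride source could cause in a β-oxy diester.

Step 3
Reactants: 4 4-(benzyloxy)-3-methoxybenzaldehyde
Product: 5 1-(benzyloxy)-2-methoxy-4-(2-methoxyethenyl)benzene (E/Z mixture, E drawn)
Conditions: MeOCH2PPh3Cl, KOtBu, THF, 0 °C to rt
Reagents that add atoms: (methoxymethyl)triphenylphosphonium chloride, COC[P+](c1ccccc1)(c1ccccc1)c1ccccc1.[Cl-]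
Why: Wittig methoxymethylenation of an aromatic aldehyde is routine, and the geometric mixture is of no consequence because the double bond is protonated in the next step.

Step 4
Reactants: 3 1-allyl 5-methyl (S)-3-hydroxypentanedioate; 5 1-(benzyloxy)-2-methoxy-4-(2-methoxyethenyl)benzene
Product: 6 1-allyl 5-methyl (3S)-3-{[2-(4-benzyloxy-3-methoxyphenyl)-1-methoxyethyl]oxy}pentanedioate (both epimers at the acetal carbon)
Conditions: CSA (cat.), CH2Cl2, 0 °C to rt; Et3N quench
Reagents that add atoms: none
Why: Acid-catalysed addition of an alcohol to an enol ether (the reaction type behind tetrahydropyranyl protection) should protonate 5 at its benzylic carbon and let the hydroxyl of 3 capture the oxocarbenium ion, with no base present that could eliminate the β-hydroxy diester.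

Step 5
Reactants: 6 1-allyl 5-methyl (3S)-3-{[2-(4-benzyloxy-3-methoxyphenyl)-1-methoxyethyl]oxy}pentanedioate
Product: 7 1-allyl 5-methyl (S)-3-{[(E)-2-(4-benzyloxy-3-methoxyphenyl)ethenyl]oxy}pentanedioate (E drawn; any Z isomer is carried along)
Conditions: TMSOTf, iPr2NEt, CH2Cl2, −20 °C to rt
Reagents that add atoms: none
Why: Silyl triflate–amine elimination of an acetal to an enol ether should ionise 6 at the more basic and less hindered methoxy oxygen (the glutarate oxygen is deactivated by its two ester-bearing arms), after which the hindered amine removes a benzylic proton to give the conjugated styryl ether.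

Step 6
Reactants: 7 1-allyl 5-methyl (S)-3-{[(E)-2-(4-benzyloxy-3-methoxyphenyl)ethenyl]oxy}pentanedioate
Product: 8 (R)-3-{[(E)-2-(4-benzyloxy-3-methoxyphenyl)ethenyl]oxy}-5-methoxy-5-oxopentanoic acid
Conditions: Pd(PPh3)4 (cat.), morpholine, THF, rt; NaH2PO4 buffer (pH 5) wash
Reagents that add atoms: none
Why: Palladium-catalysed allyl transfer from the ester to morpholine (Tsuji–Trost deallylation) should release the acid under neutral conditions that spare the methyl ester, the benzyl ether and the styryl ether, which hydrolyses far more slowly than a simple vinyl ether.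

Step 7
Reactants: 8 (R)-3-{[(E)-2-(4-benzyloxy-3-methoxyphenyl)ethenyl]oxy}-5-methoxy-5-oxopentanoic acid
Product: 9 methyl (S)-3-{[(E)-2-(4-benzyloxy-3-methoxyphenyl)ethenyl]oxy}-5-oxo-5-(phenylselanyl)pentanoate
Conditions: (PhSe)2, PBu3, CH2Cl2, 0 °C to rt
Reagents that add atoms: diphenyl diselenide, c1ccc([Se][Se]c2ccccc2)cc1
Why: Phosphine–diselenide activation of a carboxylic acid (acyloxyphosphonium ion captured by benzeneselenolate) should give the Se-phenyl selenoester without base, so the β-styryloxy group is not eliminated.

Step 8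
Reactants: 9 methyl (S)-3-{[(E)-2-(4-benzyloxy-3-methoxyphenyl)ethenyl]oxy}-5-oxo-5-(phenylselanyl)pentanoate
Product: 10 methyl 2-[(2R,5R)-5-(4-benzyloxy-3-methoxybenzyl)-4-oxotetrahydrofuran-2-yl]acetate (2,5-cis)
Conditions: Bu3SnH (slow addition), AIBN, benzene (0.01 M), 80 °C
Reagents that add atoms: none
Why: A stannyl radical abstracts the phenylselanyl group of 9, the acyl radical centred on C3 adds to the oxygen-bearing alkene carbon C2, and the benzylic radical left on C1' takes hydrogen from Bu3SnH to carry the chain. The closest known reaction type is the hydride-mediated 5-exo cyclisation of acyl selenides onto β-alkoxyacrylates to cis-2,5-disubstituted tetrahydrofuran-3-ones, with the aryl group here taking over the radical-stabilising role of the ester, as in acyl radical additions to styrenes. The oxolane ring closes in the 5-exo-trig mode, preferred over 6-endo attack at C1' on stereoelectronic grounds and because only the exo path produces a benzylic radical. The new stereocentre C2 is set under control of C5 via a chair-like arrangement in which the acetate arm on C5 occupies a pseudoequatorial site and the vinyl ether adopts the s-trans conformation, so the 2,5-cis ketone results from either alkene geometry. The step needs ring closure to outrun hydrogen transfer to the acyl radical and decarbonylation, which the low stationary stannane concentration and the fast addition to a styrene-type acceptor should secure. Bu3SnH is preferred to a silane because it is the better hydrogen donor toward the stabilised benzylic radical, whose stabilisation also disfavours ring expansion by 1,2-acyl shift.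

Step 9
Reactants: 10 methyl 2-[(2R,5R)-5-(4-benzyloxy-3-methoxybenzyl)-4-oxotetrahydrofuran-2-yl]acetate
Product: 11 methyl 2-[(2R,4R,5R)-5-(4-benzyloxy-3-methoxybenzyl)-4-hydroxytetrahydrofuran-2-yl]acetate (all-cis)
Conditions: Li[HB(sec-Bu)3], THF, −78 °C; aq. NH4Cl
Reagents that add atoms: none
Why: Hindered trialkylborohydride reduction of a cyclic ketone should deliver hydride to the ring face opposite the two cis substituents, placing the new hydroxyl cis to both (4R in the name numbering), while the methyl ester is inert at this temperature.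

Step 10
Reactants: 11 methyl 2-[(2R,4R,5R)-5-(4-benzyloxy-3-methoxybenzyl)-4-hydroxytetrahydrofuran-2-yl]acetate
Product: 12 2-[(2R,4R,5R)-5-(4-benzyloxy-3-methoxybenzyl)-4-hydroxytetrahydrofuran-2-yl]-N-methoxy-N-methylacetamide
Conditions: MeNHOMe·HCl, AlMe3, CH2Cl2, 0 °C to rt; aq. potassium sodium tartrate
Reagents that add atoms: N,O-dimethylhydroxylamine hydrochloride, CNOC.Cl
Why: Aluminium amide aminolysis of an ester (Weinreb amide formation) is Lewis acidic and not basic, so it should convert the ester without β-elimination of the ring oxygen, and any material that has lactonised onto the cis hydroxyl is opened by the same reagent to 12.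

Step 11
Reactants: 12 2-[(2R,4R,5R)-5-(4-benzyloxy-3-methoxybenzyl)-4-hydroxytetrahydrofuran-2-yl]-N-methoxy-N-methylacetamide; 13 1-(benzyloxy)-4-bromo-2-methoxybenzene
Product: 15 1-[4-(benzyloxy)-3-methoxyphenyl]-2-[(2R,4R,5R)-5-(4-benzyloxy-3-methoxybenzyl)-4-hydroxytetrahydrofuran-2-yl]ethan-1-one, via (4-benzyloxy-3-methoxyphenyl)lithium 14 (not isolated)
Conditions: 13, n-BuLi, THF, −78 °C; then 12, −78 to −40 °C; aq. NH4Cl
Reagents that add atoms: none
Why: Bromine–lithium exchange followed by Weinreb ketone synthesis should stop at the ketone because the chelated tetrahedral adduct survives until work-up; an excess of 14 is used because one equivalent is consumed by the free hydroxyl.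

Step 12
Reactants: 15 1-[4-(benzyloxy)-3-methoxyphenyl]-2-[(2R,4R,5R)-5-(4-benzyloxy-3-methoxybenzyl)-4-hydroxytetrahydrofuran-2-yl]ethan-1-one
Product: 16 Renealtin A, 1-(4-hydroxy-3-methoxyphenyl)-2-[(2R,4R,5R)-4-hydroxy-5-(4-hydroxy-3-methoxybenzyl)tetrahydrofuran-2-yl]ethan-1-one
Conditions: H2 (1 atm), Pd/C, EtOAc–MeOH, rt
Reagents that add atoms: none
Why: Catalytic hydrogenolysis of the two aryl benzyl ethers is fast under neutral conditions and should leave the electron-rich aryl ketone, the secondary alcohol and the three stereocentres untouched when stopped at complete debenzylation.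

Compound list
1 | (R)-3-[(tert-butyldimethylsilyl)oxy]-5-methoxy-5-oxopentanoic acid | COC(=O)C[C@@H](CC(=O)O)O[Si](C)(C)C(C)(C)C | starting material
2 | 1-allyl 5-methyl (S)-3-[(tert-butyldimethylsilyl)oxy]pentanedioate | COC(=O)C[C@@H](CC(=O)OCC=C)O[Si](C)(C)C(C)(C)C | intermediate
3 | 1-allyl 5-methyl (S)-3-hydroxypentanedioate | COC(=O)C[C@@H](CC(=O)OCC=C)O | intermediate
4 | 4-(benzyloxy)-3-methoxybenzaldehyde | COc1cc(C=O)ccc1OCc1ccccc1 | starting material
5 | 1-(benzyloxy)-2-methoxy-4-(2-methoxyethenyl)benzene (E/Z mixture, E drawn) | CO/C=C/c1ccc(OCc2ccccc2)c(OC)c1 | intermediate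
6 | 1-allyl 5-methyl (3S)-3-{[2-(4-benzyloxy-3-methoxyphenyl)-1-methoxyethyl]oxy}pentanedioate (acetal epimers) | COC(=O)C[C@@H](CC(=O)OCC=C)OC(OC)Cc1ccc(OCc2ccccc2)c(OC)c1 | intermediate
7 | 1-allyl 5-methyl (S)-3-{[(E)-2-(4-benzyloxy-3-methoxyphenyl)ethenyl]oxy}pentanedioate | COC(=O)C[C@@H](CC(=O)OCC=C)O/C=C/c1ccc(OCc2ccccc2)c(OC)c1 | intermediate
8 | (R)-3-{[(E)-2-(4-benzyloxy-3-methoxyphenyl)ethenyl]oxy}-5-methoxy-5-oxopentanoic acid | COC(=O)C[C@@H](CC(=O)O)O/C=C/c1ccc(OCc2ccccc2)c(OC)c1 | intermediate
9 | methyl (S)-3-{[(E)-2-(4-benzyloxy-3-methoxyphenyl)ethenyl]oxy}-5-oxo-5-(phenylselanyl)pentanoate | COC(=O)C[C@@H](CC(=O)[Se]c1ccccc1)O/C=C/c1ccc(OCc2ccccc2)c(OC)c1 | intermediate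
10 | methyl 2-[(2R,5R)-5-(4-benzyloxy-3-methoxybenzyl)-4-oxotetrahydrofuran-2-yl]acetate | COc1cc(C[C@H]2O[C@@H](CC(=O)OC)CC2=O)ccc1OCc1ccccc1 | intermediate
11 | methyl 2-[(2R,4R,5R)-5-(4-benzyloxy-3-methoxybenzyl)-4-hydroxytetrahydrofuran-2-yl]acetate | COc1cc(C[C@H]2O[C@@H](CC(=O)OC)C[C@H]2O)ccc1OCc1ccccc1 | intermediate
12 | 2-[(2R,4R,5R)-5-(4-benzyloxy-3-methoxybenzyl)-4-hydroxytetrahydrofuran-2-yl]-N-methoxy-N-methylacetamide | COc1cc(C[C@H]2O[C@@H](CC(=O)N(C)OC)C[C@H]2O)ccc1OCc1ccccc1 | intermediate
13 | 1-(benzyloxy)-4-bromo-2-methoxybenzene | COc1cc(Br)ccc1OCc1ccccc1 | starting material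
14 | (4-benzyloxy-3-methoxyphenyl)lithium | COc1cc([Li])ccc1OCc1ccccc1 | intermediate
15 | 1-[4-(benzyloxy)-3-methoxyphenyl]-2-[(2R,4R,5R)-5-(4-benzyloxy-3-methoxybenzyl)-4-hydroxytetrahydrofuran-2-yl]ethan-1-one | COc1cc(C[C@H]2O[C@@H](CC(=O)c3ccc(OCc4ccccc4)c(OC)c3)C[C@H]2O)ccc1OCc1ccccc1 | intermediate
16 | Renealtin A, 1-(4-hydroxy-3-methoxyphenyl)-2-[(2R,4R,5R)-4-hydroxy-5-(4-hydroxy-3-methoxybenzyl)tetrahydrofuran-2-yl]ethan-1-one | COc1cc(C[C@H]2O[C@@H](CC(=O)c3ccc(O)c(OC)c3)C[C@H]2O)ccc1O | target

Total step count: 12. Longest linear sequence: 11 steps (from 1 to 16 through steps 1, 2 and 4 to 12).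

Steps most likely to fail

Step 8. The acyl radical may take hydrogen from the stannane before it closes the ring, because the electron-rich styryl ether is not polarity-matched to a nucleophilic acyl radical. The chain may also stall because the stabilised benzylic radical abstracts hydrogen slowly. The fallback sets out from 9 and changes both the radical precursor and the chain carrier. Reduction of the selenoester with Bu3SnH and catalytic Pd(PPh3)4 in benzene at rt should give the aldehyde methyl (R)-3-{[(E)-2-(4-benzyloxy-3-methoxyphenyl)ethenyl]oxy}-5-oxopentanoate F1. Thiol-catalysed radical-chain hydroacylation (tert-dodecanethiol cat., AIBN, dioxane, 70 °C) should then cyclise F1 in the same 5-exo sense: a thiyl radical abstracts the formyl hydrogen, and the thiol, a fast donor toward benzylic radicals, closes the chain. No stannane is present to intercept the acyl radical. The route is rejoined at 10.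

Step 5. The acetal may ionise with loss of the glutarate oxygen instead of methoxide, which would return 5 and silylated 3, or the esters may be silyl-enolised and then eliminate. The fallback sets out from 4 and 3 and avoids the acetal altogether. Boron-Wittig olefination of 4 with CH2(Bpin)2 and lithium 2,2,6,6-tetramethylpiperidide (THF, −78 °C to rt) should give 2-[(E)-2-(4-benzyloxy-3-methoxyphenyl)ethenyl]-4,4,5,5-tetramethyl-1,3,2-dioxaborolane F2. KHF2 in aqueous methanol should convert it into potassium (E)-[2-(4-benzyloxy-3-methoxyphenyl)ethenyl]trifluoroborate F3. Oxidative Chan–Lam-type coupling of F3 with alcohol 3 (Cu(OAc)2 cat., DMAP, 4 Å MS, O2, CH2Cl2, rt) should form the vinyl C–O bond directly under near-neutral conditions with retention of alkene geometry. The route is rejoined at 7, which also makes step 4 unnecessary.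

Step 11. The aryllithium may deprotonate alpha to the amide, which would open the oxolane by β-elimination of the ring oxygen, or the addition may stall on the aggregated lithium alkoxide. The fallback sets out from 12 and moves the C–C bond formation to a far more electrophilic carbonyl. LiAlH4 (THF, −78 °C) should reduce the Weinreb amide to 2-[(2R,4R,5R)-5-(4-benzyloxy-3-methoxybenzyl)-4-hydroxytetrahydrofuran-2-yl]acetaldehyde F4. Addition of aryllithium 14 at −78 °C should give 1-[4-(benzyloxy)-3-methoxyphenyl]-2-[(2S,4R,5R)-5-(4-benzyloxy-3-methoxybenzyl)-4-hydroxytetrahydrofuran-2-yl]ethan-1-ol F5 as a mixture of carbinol epimers; the ring geometry is unchanged and the descriptor at C2 differs only through priorities. MnO2 (CH2Cl2, rt) should oxidise only the benzylic hydroxyl. The route is rejoined at 15.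

Further compounds
F1 | step 8 | methyl (R)-3-{[(E)-2-(4-benzyloxy-3-methoxyphenyl)ethenyl]oxy}-5-oxopentanoate | COC(=O)C[C@@H](CC=O)O/C=C/c1ccc(OCc2ccccc2)c(OC)c1
F2 | step 5 | 2-[(E)-2-(4-benzyloxy-3-methoxyphenyl)ethenyl]-4,4,5,5-tetramethyl-1,3,2-dioxaborolane | COc1cc(/C=C/B2OC(C)(C)C(C)(C)O2)ccc1OCc1ccccc1
F3 | step 5 | potassium (E)-[2-(4-benzyloxy-3-methoxyphenyl)ethenyl]trifluoroborate | COc1cc(/C=C/[B-](F)(F)F)ccc1OCc1ccccc1.[K+]
F4 | step 11 | 2-[(2R,4R,5R)-5-(4-benzyloxy-3-methoxybenzyl)-4-hydroxytetrahydrofuran-2-yl]acetaldehyde | COc1cc(C[C@H]2O[C@@H](CC=O)C[C@H]2O)ccc1OCc1ccccc1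
F5 | step 11 | 1-[4-(benzyloxy)-3-methoxyphenyl]-2-[(2S,4R,5R)-5-(4-benzyloxy-3-methoxybenzyl)-4-hydroxytetrahydrofuran-2-yl]ethan-1-ol (carbinol epimers) | COc1cc(C[C@H]2O[C@@H](CC(O)c3ccc(OCc4ccccc4)c(OC)c3)C[C@H]2O)ccc1OCc1ccccc1
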